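**Retrosynthetic overview**
1. Selaginellin F (12) ⇐ acid unveiling (loss of two THP groups, dehydration of triaryl carbinol 11 to the quinone methide) ⇐ twofold addition of aryllithium 10 to the lactone carbonyl of 8; the ring opening sets the 2'-OH free.
2. Lactone 8 ⇐ Sonogashira coupling of bromolactone 5 with 4-ethynylphenol 6; 5 ⇐ borane reduction of the free acid in 4.
3. Lactone acid 4 ⇐ 2-bromoisophthalic acid 1 + 4-iodophenyl acetate 2: ortho C–H arylation, then the key C2'–O bond by carboxylate-directed C–H acyloxylation (lactonisation). This installs the second resorcinol oxygen and tells the two carboxyl groups apart.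
4. Ring order: all four benzene rings are bought; the pyranone ring is the only ring made (step 1) and is opened again in step 4; the cyclohexadienone arises last by dehydration.

Assumption: the SMILES contains no stereocentre and no fixed axis, so the target is made as the single achiral compound drawn (THP acetal carbons are racemic and are lost in step 4); 4-ethynylphenol is taken as a catalogue compound, stored cold.

**Step 1**
Reactants: 1 2-bromoisophthalic acid; 2 4-iodophenyl acetate
Product: 4 3-(acetyloxy)-7-bromo-6-oxo-6H-benzo[c]chromene-8-carboxylic acid, via biaryl diacid 3 (not isolated)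
Conditions: 1 (2.5 equiv), 2 (1 equiv), Pd(OAc)2 (10 mol%), AgOAc (1.05 equiv), AcOH, 120 °C; filter off silver iodide; then KOAc (2 equiv), PhI(OAc)2 (2 equiv), 100 °C; surplus 1 recovered
Reagents that add atoms: none
Why: Proposed new method: a one-flask, single-catalyst palladium relay from a benzoic acid C–H bond and an aryl iodide to a dibenzo-α-pyranone, not shown as one operation nor on a 2-haloisophthalic acid – first the carboxylate directs cyclopalladation of C4–H by divalent palladium, oxidative addition of 2 gives a tetravalent palladium aryl, C–C reductive elimination gives 3 and AgOAc removes the iodide (C–Br is inert because no zerovalent palladium is involved; excess 1 keeps diarylation low); after the silver iodide is filtered off (so the oxidant cannot turn it into an iodinating agent), the carboxylate flanked by Br and the new ring directs palladation of C2'–H through a seven-membered palladacycle, PhI(OAc)2 oxidises it to tetravalent palladium and C–O reductive elimination closes the lactone (any C2'–OAc product lactonises in hot AcOH), so only the carboxyl next to the new ring is used; closest known reaction types are the Pd(OAc)2/AgOAc/AcOH ortho C–H arylation of benzoic acids with aryl iodides and the Pd(OAc)2/PhI(OAc)2 dehydrogenative C–H lactonisation of 2-arylbenzoic acids, each run separately on mono-acids; no stereocentre is formed.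

**Step 2**
Reactants: 4 3-(acetyloxy)-7-bromo-6-oxo-6H-benzo[c]chromene-8-carboxylic acid
Product: 5 7-bromo-8-(hydroxymethyl)-6-oxo-6H-benzo[c]chromen-3-yl acetate
Conditions: BH3·SMe2 (2.5 equiv), THF, 0 °C → rt; MeOH quench
Reagents that add atoms: none
Why: Chemoselective borane reduction of a carboxylic acid: the acyloxyborane formed from the free acid is reduced far faster than the aryl lactone or the aryl acetate, and the C–Br bond is untouched; no stereocentre is formed.

**Step 3**
Reactants: 5 7-bromo-8-(hydroxymethyl)-6-oxo-6H-benzo[c]chromen-3-yl acetate; 6 4-ethynylphenol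
Product: 8 3-hydroxy-8-(hydroxymethyl)-7-[(4-hydroxyphenyl)ethynyl]-6H-benzo[c]chromen-6-one, via acetate 7 (not isolated)
Conditions: PdCl2(PhCN)2 (3 mol%), [HP(t-Bu)3]BF4 (6 mol%), CuI (3 mol%), i-Pr2NH, dioxane, degassed, 40 °C; then MeOH, K2CO3 (0.3 equiv), rt; dilute HCl work-up
Reagents that add atoms: none
Why: Sonogashira coupling: zerovalent palladium with the bulky electron-rich P(t-Bu)3 inserts into the doubly ortho-substituted C–Br bond (activated by the ortho lactone carbonyl) at a temperature the free phenol alkyne tolerates; catalytic methanolysis then removes the aryl acetate (including any acetyl that has moved to the other phenol) to give one product, and acidification re-closes any opened lactone; no stereocentre is formed.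

**Step 4**
Reactants: 8 3-hydroxy-8-(hydroxymethyl)-7-[(4-hydroxyphenyl)ethynyl]-6H-benzo[c]chromen-6-one; 9 2-(4-bromophenoxy)tetrahydro-2H-pyran
Product: 12 selaginellin F, via aryllithium 10 (not isolated), via triaryl carbinol 11 (not isolated)
Conditions: 9 (9.5 equiv), n-BuLi (9 equiv), THF, −78 °C; add 8, −78 °C → rt; then 2 M aq. HCl, 0 °C → rt; NaHCO3 to pH 6
Reagents that add atoms: none
Why: Bromine–lithium exchange gives 10; three equivalents deprotonate the OH groups, one adds to the aryl lactone carbonyl and the tetrahedral intermediate collapses to a diaryl ketone by expelling the phenoxide (the acyl C–O bond breaks, the aryl C2'–O bond made in step 1 stays as the 2'-OH), a further equivalent adds to the ketone to give 11 (double organolithium addition to a lactone); aqueous acid cleaves both THP acetals and ionises the doubly para-oxygenated trityl carbinol, and loss of a phenolic proton gives the quinone methide (fuchsone formation); no stereocentre is formed.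

**Compound list**
1 | 2-bromoisophthalic acid (2-bromobenzene-1,3-dicarboxylic acid) | OC(=O)c1cccc(C(=O)O)c1Br | starting material
2 | 4-iodophenyl acetate | CC(=O)Oc1ccc(I)cc1 | starting material
3 | 4'-(acetyloxy)-3-bromobiphenyl-2,4-dicarboxylic acid | CC(=O)Oc1ccc(cc1)-c1ccc(C(=O)O)c(Br)c1C(=O)O | intermediate
4 | 3-(acetyloxy)-7-bromo-6-oxo-6H-benzo[c]chromene-8-carboxylic acid | CC(=O)Oc1ccc2c(c1)OC(=O)c1c(Br)c(C(=O)O)ccc1-2 | intermediate
5 | 7-bromo-8-(hydroxymethyl)-6-oxo-6H-benzo[c]chromen-3-yl acetate | CC(=O)Oc1ccc2c(c1)OC(=O)c1c(Br)c(CO)ccc1-2 | intermediate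
6 | 4-ethynylphenol | C#Cc1ccc(O)cc1 | starting material
7 | 8-(hydroxymethyl)-7-[(4-hydroxyphenyl)ethynyl]-6-oxo-6H-benzo[c]chromen-3-yl acetate | CC(=O)Oc1ccc2c(c1)OC(=O)c1c(C#Cc3ccc(O)cc3)c(CO)ccc1-2 | intermediate
8 | 3-hydroxy-8-(hydroxymethyl)-7-[(4-hydroxyphenyl)ethynyl]-6H-benzo[c]chromen-6-one | Oc1ccc2c(c1)OC(=O)c1c(C#Cc3ccc(O)cc3)c(CO)ccc1-2 | intermediate
9 | 2-(4-bromophenoxy)tetrahydro-2H-pyran (racemic at the acetal carbon) | Brc1ccc(OC2CCCCO2)cc1 | starting material
10 | [4-(tetrahydro-2H-pyran-2-yloxy)phenyl]lithium (racemic at the acetal carbon) | [Li]c1ccc(OC2CCCCO2)cc1 | intermediate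
11 | {2',4'-dihydroxy-4-(hydroxymethyl)-3-[(4-hydroxyphenyl)ethynyl]biphenyl-2-yl}bis[4-(tetrahydro-2H-pyran-2-yloxy)phenyl]methanol (mixture of acetal diastereomers) | OC(c1ccc(OC2CCCCO2)cc1)(c1ccc(OC2CCCCO2)cc1)c1c(-c2ccc(O)cc2O)ccc(CO)c1C#Cc1ccc(O)cc1 | intermediate
12 | selaginellin F, 4-[{2',4'-dihydroxy-4-(hydroxymethyl)-3-[(4-hydroxyphenyl)ethynyl]biphenyl-2-yl}(4-hydroxyphenyl)methylidene]cyclohexa-2,5-dien-1-one (achiral) | O=C1C=CC(=C(c2ccc(O)cc2)c2c(-c3ccc(O)cc3O)ccc(CO)c2C#Cc2ccc(O)cc2)C=C1 | target

**Totals**
Total step count: 4. Longest linear sequence: 4 steps (1 → 4 → 5 → 8 → 12).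

**Steps most likely to fail**

Step 1 (the proposed relay). The risks are diarylation of 1, silver-promoted protodecarboxylation of the bromo acid, and a second stage disturbed by residues of the first. The fallback uses known chemistry and sets out from 1 and 2: only the Pd(OAc)2/AgOAc/AcOH ortho-arylation is run, diacid 3 is isolated, and the lactone is closed in a separate flask by the known copper-catalysed aroyloxy-radical cyclisation of 2-arylbenzoic acids (Cu(OAc)2 cat., dibenzoyl peroxide, hexafluoroisopropanol, 75 °C). This is a radical C–O closure instead of a reductive elimination at palladium. It returns to the route at 4 and makes no compound outside the list, F0.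

Step 3. The risk is slow oxidative addition at the hindered bromide at temperatures where free 4-ethynylphenol dimerises or polymerises. The fallback sets out from 5 and forms the aryl–alkyne bond from the other side. Compound 5 is coupled with trimethylsilylacetylene, which can be heated (PdCl2(PPh3)2, CuI, Et3N, 70 °C), to give the silyl alkyne 8-(hydroxymethyl)-6-oxo-7-[(trimethylsilyl)ethynyl]-6H-benzo[c]chromen-3-yl acetate F1. K2CO3 in MeOH removes silicon and acetate together to give the terminal alkyne 7-ethynyl-3-hydroxy-8-(hydroxymethyl)-6H-benzo[c]chromen-6-one F2. F2 is coupled with cheap 4-iodophenol at room temperature (PdCl2(PPh3)2, CuI, Et3N). The fallback returns at 8.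

Step 4. The risks are an insoluble trilithium salt of 8, a stalled second addition to the hindered ketone, and, in the acid stage, addition of the free 2'-OH to the cation to give the isomeric 6,6-diaryl-6H-benzo[c]chromene. The fallback sets out from 8 and protects first: TBSCl and imidazole in DMF give the tris-silyl ether 3-[(tert-butyldimethylsilyl)oxy]-8-{[(tert-butyldimethylsilyl)oxy]methyl}-7-({4-[(tert-butyldimethylsilyl)oxy]phenyl}ethynyl)-6H-benzo[c]chromen-6-one F3. Addition of 10 (3 equiv, THF, −78 °C → 0 °C) to this soluble lactone gives the carbinol {4'-[(tert-butyldimethylsilyl)oxy]-4-{[(tert-butyldimethylsilyl)oxy]methyl}-3-({4-[(tert-butyldimethylsilyl)oxy]phenyl}ethynyl)-2'-hydroxybiphenyl-2-yl}bis[4-(tetrahydro-2H-pyran-2-yloxy)phenyl]methanol F4. Bu4NF (THF, 0 °C) followed by AcOH/H2O at 45 °C removes silicon, THP and water under buffered conditions without mineral acid. The fallback returns at 12.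

**Further compounds**
F0 | step 1 | none | none
F1 | step 3 | 8-(hydroxymethyl)-6-oxo-7-[(trimethylsilyl)ethynyl]-6H-benzo[c]chromen-3-yl acetate | CC(=O)Oc1ccc2c(c1)OC(=O)c1c(C#C[Si](C)(C)C)c(CO)ccc1-2
F2 | step 3 | 7-ethynyl-3-hydroxy-8-(hydroxymethyl)-6H-benzo[c]chromen-6-one | Oc1ccc2c(c1)OC(=O)c1c(C#C)c(CO)ccc1-2
F3 | step 4 | 3-[(tert-butyldimethylsilyl)oxy]-8-{[(tert-butyldimethylsilyl)oxy]methyl}-7-({4-[(tert-butyldimethylsilyl)oxy]phenyl}ethynyl)-6H-benzo[c]chromen-6-one | CC(C)(C)[Si](C)(C)Oc1ccc2c(c1)OC(=O)c1c(C#Cc3ccc(O[Si](C)(C)C(C)(C)C)cc3)c(CO[Si](C)(C)C(C)(C)C)ccc1-2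
F4 | step 4 | {4'-[(tert-butyldimethylsilyl)oxy]-4-{[(tert-butyldimethylsilyl)oxy]methyl}-3-({4-[(tert-butyldimethylsilyl)oxy]phenyl}ethynyl)-2'-hydroxybiphenyl-2-yl}bis[4-(tetrahydro-2H-pyran-2-yloxy)phenyl]methanol | OC(c1ccc(OC2CCCCO2)cc1)(c1ccc(OC2CCCCO2)cc1)c1c(-c2ccc(O[Si](C)(C)C(C)(C)C)cc2O)ccc(CO[Si](C)(C)C(C)(C)C)c1C#Cc1ccc(O[Si](C)(C)C(C)(C)C)cc1
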